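**Strategy.** The cyclohexanone ring (C1, C10–C14; briarane numbering) is disconnected across C1–C14 and C10–C11: its C12 ketone/C14 oxygen pair and the C2 oxygen beside quaternary C1 are the retron of a Diels–Alder reaction between a 1-methoxy-3-silyloxy diene and a C2-keto C1=C10 enone. One cycloaddition thus annulates the six-membered ring onto a preformed lactone-fused ten-membered ring, making both C–C bonds, the quaternary centre C1 and the trans ring fusion. The precursor is a germacranolide-like (E)-2-methylcyclodecenone, built from (R)-malic acid, whose temporary (9R)-acetoxy group steers the diene to the required face and is later corrected by oxidation and reduction.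

Key step: step 16

Remarks.
- Locants C1–C20 follow briarane numbering of the target in all intermediates.
- Assumption: the C17 epimer with the methyl anti to the C9 branch (cis to 8-OH) is the thermodynamically preferred lactone.
- Assumption: in the E-cyclodecenone 21 only the outer alkene face is open, with H-9 lying in the alkene plane (least A1,3 strain with C15). The same model is used for C5=C6 in step 26.
- The C11 and C14 configurations drawn for 26–33 are those of the expected endo adduct. They do not matter, because C14 becomes sp2 in step 22 and C11 is reset in step 23.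

Step 1
Reactants: 1 tert-butyldimethyl(pent-4-yn-1-yloxy)silane
Product: 3 (E)-6-(tert-butyldimethylsilyloxy)-3-methylhex-2-en-1-ol, via alkenylalane 2 (not isolated)
Conditions: AlMe3, Cp2ZrCl2 (cat.), CH2Cl2, 0 °C to rt; then n-BuLi, (CH2O)n, THF, −78 °C to rt; aq. HCl
Reagents that add atoms: trimethylaluminium C[Al](C)C; formaldehyde (from paraformaldehyde) C=O
Why: Zirconium-catalysed Negishi carboalumination adds methyl and aluminium syn across the terminal alkyne, and hydroxymethylation of the alkenylalanate with retention fixes the E trisubstituted alkene (later C5=C6 with C16).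

Step 2
Reactants: 3 (E)-6-(tert-butyldimethylsilyloxy)-3-methylhex-2-en-1-ol
Product: 4 (E)-6-(tert-butyldimethylsilyloxy)-3-methylhex-2-enal
Conditions: MnO2, CH2Cl2, rt
Reagents that add atoms: none
Why: Allylic oxidation with MnO2 should give the enal without E/Z isomerisation.

Step 3
Reactants: 5 (R)-malic acid
Product: 6 cis-dioxolanone acid 2-[(2R,4R)-2-tert-butyl-5-oxo-1,3-dioxolan-4-yl]acetic acid
Conditions: t-BuCHO, TsOH (cat.), H2SO4 (cat.), pentane, reflux, Dean–Stark
Reagents that add atoms: pivalaldehyde CC(C)(C)C=O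
Why: Acid-catalysed acetalisation of the α-hydroxy acid gives the cis dioxolanone under thermodynamic control, storing the malate stereocentre in the acetal carbon (self-regeneration of stereocentres).

Step 4
Reactants: 6 cis-dioxolanone acid; 4 (E)-6-(tert-butyldimethylsilyloxy)-3-methylhex-2-enal
Product: 9 spiro lactone–dioxolanone, via dilithium enolate 7 (not isolated), via aldol hydroxy acid 8 (not isolated)
Conditions: LiHMDS (2.2 equiv), THF, −78 °C; 4, −78 °C; aq. HCl (pH 3); then PPTS (cat.), CH2Cl2, rt
Reagents that add atoms: none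
Why: Aldol addition of the dioxolanone enolate to the enal should occur anti to the tert-butyl group (C8, net retention) and through a chair Zimmerman–Traxler transition state of the ring-fixed enolate (C7–O anti to C8–O), after which the γ-hydroxy acid lactonises.

Step 5
Reactants: 9 spiro lactone–dioxolanone
Product: 11 ynone lactone, via lithium hemiketal alkoxide 10 (not isolated)
Conditions: 1-propynyllithium (1.1 equiv), THF, −78 °C; AcOH quench
Reagents that add atoms: 1-propynyllithium CC#C[Li]
Why: Acetylide addition to the acylal-type dioxolanone carbonyl, which is more electrophilic than the γ-lactone, gives a tetrahedral alkoxide that survives until work-up and then releases pivalaldehyde and the free C8 hydroxyl (nucleophilic acyl substitution stopping at the ketone).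

Step 6
Reactants: 11 ynone lactone
Product: 12 (9R)-propargylic diol
Conditions: RuCl[(S,S)-TsDPEN](p-cymene) (cat.), HCO2H/Et3N (5:2), CH2Cl2, rt
Reagents that add atoms: none
Why: Noyori asymmetric transfer hydrogenation of the ynone is reagent-controlled, and the (S,S)-catalyst (alkynyl group in the place normally taken by an aryl group) should give the 9R carbinol, chosen on purpose as the unnatural C9 epimer.

Step 7
Reactants: 12 (9R)-propargylic diol
Product: 14 C17-methyl lactone diol, via trilithium lactone enolate 13 (not isolated)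
Conditions: LDA (3.3 equiv), THF, −78 °C; MeI, −78 to −30 °C; aq. NH4Cl; then DBU (cat.), PhMe, 40 °C
Reagents that add atoms: iodomethane CI
Why: Enolate alkylation of the lactone introduces C18, and base equilibration through the enolate should then give the more stable C17 epimer with the methyl anti to the C9 branch, which is the target configuration.

Step 8
Reactants: 14 C17-methyl lactone diol
Product: 15 (9R)-propargylic acetate
Conditions: Ac2O, pyridine, DMAP (cat.), CH2Cl2, 0 °C
Reagents that add atoms: acetic anhydride CC(=O)OC(C)=O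
Why: DMAP-catalysed acylation of the secondary alcohol leaves the hindered tertiary C8 hydroxyl free and removes the alkoxide that could misdirect the following hydrometalation.

Step 9
Reactants: 15 (9R)-propargylic acetate
Product: 17 (E)-vinyl iodide, via alkenylzirconocene 16 (not isolated)
Conditions: Cp2Zr(H)Cl (2.5 equiv), THF, 0 °C to rt; then I2, 0 °C
Reagents that add atoms: iodine II
Why: Syn hydrozirconation places zirconium on the less hindered methyl-bearing alkyne carbon (C1), and iodinolysis with retention gives the E-vinyl iodide (C9 cis to C15).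

Step 10
Reactants: 17 (E)-vinyl iodide
Product: 18 primary alcohol
Conditions: HF·pyridine, THF/pyridine, 0 °C
Reagents that add atoms: none
Why: Fluoride cleaves the primary silyl ether (desilylation) without touching acetate, lactone or vinyl iodide.

Step 11
Reactants: 18 primary alcohol
Product: 19 aldehyde
Conditions: Dess–Martin periodinane, NaHCO3, CH2Cl2, 0 °C to rt
Reagents that add atoms: none
Why: Dess–Martin oxidation of the primary alcohol under buffered conditions.

Step 12
Reactants: 19 aldehyde
Product: 20 macrocyclic allylic alcohol (C2 epimers)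
Conditions: CrCl2 (8 equiv), NiCl2 (cat.), DMSO/THF, 2 mM, rt
Reagents that add atoms: none
Why: Intramolecular Nozaki–Hiyama–Kishi reaction: the alkenylchromium forms with retention of alkene geometry and adds to the aldehyde at high dilution to close the ten-membered ring, and the C2 carbinol mixture is inconsequential because it is oxidised next.

Step 13
Reactants: 20 macrocyclic allylic alcohol
Product: 21 ten-membered (E)-enone lactone
Conditions: Dess–Martin periodinane, NaHCO3, CH2Cl2, 0 °C
Reagents that add atoms: none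
Why: Dess–Martin oxidation of the allylic alcohol gives the strained E-2-methyl enone that serves as dienophile.

Step 14
Reactants: 22 (E)-4-methoxybut-3-en-2-one
Product: 24 (E)-1-methoxypent-1-en-3-one, via lithium dienolate 23 (not isolated)
Conditions: LDA, THF, −78 °C; MeI, −78 to −20 °C
Reagents that add atoms: iodomethane CI
Why: Kinetic α′-deprotonation of the vinylogous ester and C-methylation of the cross-conjugated enolate (enolate alkylation).

Step 15
Reactants: 24 (E)-1-methoxypent-1-en-3-one
Product: 25 (1E,3Z)-1-methoxy-3-(tert-butyldimethylsilyloxy)penta-1,3-diene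
Conditions: TBSOTf, Et3N, Et2O, 0 °C
Reagents that add atoms: tert-butyldimethylsilyl triflate CC(C)(C)[Si](C)(C)OS(=O)(=O)C(F)(F)F
Why: Soft enolisation gives the Z silyl enol ether, i.e. the Danishefsky-type diene (silyl enol ether formation).

Step 16
Reactants: 21 ten-membered (E)-enone lactone; 25 (1E,3Z)-1-methoxy-3-(tert-butyldimethylsilyloxy)penta-1,3-diene
Product: 26 Diels–Alder adduct
Conditions: 25 (5 equiv), Eu(fod)3 (10 mol %), PhMe, 60 °C, sealed tube
Reagents that add atoms: none
Why: Normal-demand Diels–Alder reaction of a Danishefsky-type diene with an enone (closest known type: Danishefsky-diene annulation of 2-substituted cycloalkenones); the six-membered ring is closed by an intermolecular, suprafacial, asynchronous [4+2] annulation that forms C10–C11 (nucleophilic diene terminus to the enone β-carbon) and C1–C14. C1 (quaternary) and C10 are set by the E geometry of the ring alkene, which translates stereospecifically into the trans ring fusion (C15 and H-10 trans). Their absolute sense is set by the face of attack: only the outer face of the trans-cyclodecene is open, the C9–C8 ring bond lies anti to the incoming diene, and with the 9R acetate the conformer with H-9 in the alkene plane exposes the face that gives 1R,10S. C14 and C11 follow from the endo rule and the diene geometry but are not needed. The step requires site selectivity (only the ketone-conjugated C1=C10 is a dienophile, C5=C6 is unactivated), regioselectivity (secured by the C2 carbonyl and the 1,3-dioxygenated diene) and reactivity of a trisubstituted enone, which the strain of the E-cycloalkene and mild Lewis acid catalysis should provide.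

Step 17
Reactants: 26 Diels–Alder adduct
Product: 27 (9R)-alcohol adduct
Conditions: K2CO3, MeOH, 0 °C
Reagents that add atoms: none
Why: Transesterification (methanolysis) removes the acetate that has served as the stereodirecting group, while the silyl enol ether and the lactone should survive the mild base.

Step 18
Reactants: 27 (9R)-alcohol adduct
Product: 28 2,9-diketone
Conditions: Dess–Martin periodinane, NaHCO3, CH2Cl2, 0 °C to rt
Reagents that add atoms: none
Why: Dess–Martin oxidation of the only oxidisable hydroxyl erases the temporary C9 stereocentre and gives the α-hydroxy ketone.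

Step 19
Reactants: 28 2,9-diketone
Product: 30 (3Z)-dienone, via bis-TMS enol ether 29 (not isolated)
Conditions: LiHMDS (2.2 equiv), TMSCl (3 equiv), THF, −78 °C; then Pd(OAc)2 (1.2 equiv), MeCN, rt
Reagents that add atoms: chlorotrimethylsilane C[Si](C)(C)Cl
Why: Kinetic enolisation of the C2 ketone can only go toward C3 (C1 is quaternary, and the C9 ketone has only the hindered C10 methine), and Saegusa–Ito oxidation of the TMS enol ether gives the enone, whose C3=C4 bond should be Z because a second E bond next to E-C5=C6 cannot be accommodated in the ten-membered ring; the tertiary hydroxyl is silylated in the same operation.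

Step 20
Reactants: 30 (3Z)-dienone
Product: 31 (2S,9S)-diol
Conditions: NaBH4, CeCl3·7H2O, MeOH/THF, −78 to −40 °C
Reagents that add atoms: none
Why: Luche 1,2-reduction of both ketones: at C9 the Felkin–Anh preferences of both flanking centres coincide (hydride anti to the C10–C1 bond and anti to the C8–O bond) and should give 9S, and at C2 hydride should add anti to the C1–C14 bond from the side of the C15 methyl to give 2S.

Step 21
Reactants: 31 (2S,9S)-diol
Product: 32 2,9-diacetate
Conditions: Ac2O, pyridine, DMAP, CH2Cl2, rt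
Reagents that add atoms: acetic anhydride CC(=O)OC(C)=O
Why: DMAP-catalysed acetylation of both secondary alcohols, the tertiary hydroxyl being masked as its TMS ether.

Step 22
Reactants: 32 2,9-diacetate
Product: 33 cyclohexenone (11-epi)
Conditions: 0.1 M HCl, THF/H2O, 0 °C
Reagents that add atoms: none
Why: Acid hydrolysis of the silyl enol ether with β-elimination of methanol (the usual unmasking of a Danishefsky adduct) gives the enone and also cleaves the tertiary TMS ether.

Step 23
Reactants: 33 cyclohexenone (11-epi)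
Product: 35 (11R)-cyclohexenone, via TMS dienol ether 34 (not isolated)
Conditions: TMSOTf (2.5 equiv), Et3N (4 equiv), CH2Cl2, −78 °C; then TBAF/AcOH (1:1), THF, −78 °C
Reagents that add atoms: none
Why: Soft enolisation can only occur at C11 (C1 is quaternary, C13 is sp2), and kinetic protonation of the cross-conjugated silyl dienol ether should occur from the α face, anti to the syn-axial C15 methyl and the adjacent C9 branch, placing C20 β (11R).

Step 24
Reactants: 35 (11R)-cyclohexenone
Product: 37 (14S)-hydroxy ketone, via C14 boronate 36 (not isolated)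
Conditions: B2pin2, CuCl (10 mol %), DPEphos, NaOt-Bu (10 mol %), MeOH (2 equiv), THF, 0 °C; then H2O2, pH 7 buffer, 0 °C
Reagents that add atoms: hydrogen peroxide OO
Why: Copper-catalysed conjugate borylation should deliver boron to C14 by axial attack anti to the C15 methyl (α face), and C–B oxidation with retention gives the 14S alcohol (β-borylation then oxidation).

Step 25
Reactants: 37 (14S)-hydroxy ketone
Product: 38 14-butanoate
Conditions: (n-PrCO)2O, pyridine, DMAP (cat.), CH2Cl2, 0 °C
Reagents that add atoms: butyric anhydride CCCC(=O)OC(=O)CCC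
Why: Esterification of the only free secondary alcohol under DMAP catalysis, the tertiary C8 hydroxyl being unreactive.

Step 26
Reactants: 38 14-butanoate
Product: 39 5,6-epoxide
Conditions: dimethyldioxirane, acetone, −40 to 0 °C
Reagents that add atoms: dimethyldioxirane CC1(C)OO1
Why: Electrophilic epoxidation should take the more electron-rich trisubstituted C5=C6 bond on its outer face (H-7 in the alkene plane, C7–C8 anti), which places the C6 oxygen with the configuration opposite to that of the chloride in the target.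

Step 27
Reactants: 39 5,6-epoxide
Product: 40 (6R)-allylic alcohol
Conditions: Cp2TiCl2 (2.5 equiv), Mn dust, THF, rt; aq. HCl work-up
Reagents that add atoms: none
Why: Titanocene(III)-mediated homolytic opening of the epoxide at the tertiary allylic C5–O bond and loss of a C16 hydrogen gives the exocyclic-methylene allylic alcohol with the C6–O bond untouched (epoxide to allylic alcohol isomerisation).

Step 28
Reactants: 40 (6R)-allylic alcohol
Product: 41 ptilosarcone
Conditions: PPh3, hexachloroacetone, CH2Cl2, −20 to 0 °C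
Reagents that add atoms: hexachloroacetone O=C(C(Cl)(Cl)Cl)C(Cl)(Cl)Cl
Why: Appel-type chlorination of the secondary allylic alcohol should proceed by SN2 displacement with inversion and without allylic transposition, converting the 6R alcohol into the 6S chloride.

**Compound list**

1 | tert-butyldimethyl(pent-4-yn-1-yloxy)silane | C#CCCCO[Si](C)(C)C(C)(C)C | starting material
2 | alkenylalane, dimethyl[(E)-5-(tert-butyldimethylsilyloxy)-2-methylpent-1-enyl]alane | C/C(CCCO[Si](C)(C)C(C)(C)C)=C\[Al](C)C | intermediate
3 | (E)-6-(tert-butyldimethylsilyloxy)-3-methylhex-2-en-1-ol | OC/C=C(\C)CCCO[Si](C)(C)C(C)(C)C | intermediate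
4 | (E)-6-(tert-butyldimethylsilyloxy)-3-methylhex-2-enal | O=C/C=C(\C)CCCO[Si](C)(C)C(C)(C)C | intermediate
5 | (R)-malic acid | O=C(O)C[C@@H](O)C(=O)O | starting material
6 | cis-dioxolanone acid, 2-[(2R,4R)-2-tert-butyl-5-oxo-1,3-dioxolan-4-yl]acetic acid | O=C1O[C@H](C(C)(C)C)O[C@@H]1CC(=O)O | intermediate
7 | dilithium enolate (carboxylate and dioxolanone enolate of 6) | CC(C)(C)[C@H]1OC([O-])=C(CC(=O)[O-])O1.[Li+].[Li+] | intermediate
8 | aldol hydroxy acid (C8 quaternary, new C7 substituent trans to t-Bu; C7–OH anti to C8–O) | O=C1O[C@H](C(C)(C)C)O[C@@]1(CC(=O)O)[C@@H](O)/C=C(\C)CCCO[Si](C)(C)C(C)(C)C | intermediate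
9 | spiro lactone–dioxolanone (γ-lactone C19–O–C7 spiro-fused at C8 to the dioxolanone; C7 bears the E-alkenyl chain) | O=C1O[C@H](C(C)(C)C)O[C@]12CC(=O)O[C@H]2/C=C(\C)CCCO[Si](C)(C)C(C)(C)C | intermediate
10 | lithium hemiketal alkoxide (propynyl adduct at C9) | CC#CC1([O-])O[C@H](C(C)(C)C)O[C@]12CC(=O)O[C@H]2/C=C(\C)CCCO[Si](C)(C)C(C)(C)C.[Li+] | intermediate
11 | ynone lactone, (4S,5S)-4-(but-2-ynoyl)-4-hydroxy-5-[(E)-5-(tert-butyldimethylsilyloxy)-2-methylpent-1-enyl]dihydrofuran-2(3H)-one (8-OH cis to the C7 alkenyl group) | CC#CC(=O)[C@]1(O)CC(=O)O[C@H]1/C=C(\C)CCCO[Si](C)(C)C(C)(C)C | intermediate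
12 | (9R)-propargylic diol (ynone of 11 reduced to the 9R carbinol) | CC#C[C@@H](O)[C@]1(O)CC(=O)O[C@H]1/C=C(\C)CCCO[Si](C)(C)C(C)(C)C | intermediate
13 | trilithium lactone enolate of 12 | CC#C[C@@H]([O-])[C@]1([O-])C=C([O-])O[C@H]1/C=C(\C)CCCO[Si](C)(C)C(C)(C)C.[Li+].[Li+].[Li+] | intermediate
14 | C17-methyl lactone diol (C17 methyl cis to 8-OH; 9R) | CC#C[C@@H](O)[C@]1(O)[C@@H](C)C(=O)O[C@H]1/C=C(\C)CCCO[Si](C)(C)C(C)(C)C | intermediate
15 | (9R)-propargylic acetate | CC#C[C@@H](OC(C)=O)[C@]1(O)[C@@H](C)C(=O)O[C@H]1/C=C(\C)CCCO[Si](C)(C)C(C)(C)C | intermediate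
16 | alkenylzirconocene (Zr on C1, syn to H-10) | C/C(=C\[C@@H](OC(C)=O)[C@]1(O)[C@@H](C)C(=O)O[C@H]1/C=C(\C)CCCO[Si](C)(C)C(C)(C)C)[Zr](Cl)(C2C=CC=C2)C3C=CC=C3 | intermediate
17 | (E)-vinyl iodide (I on C1; C9 cis to C15) | C/C(I)=C\[C@@H](OC(C)=O)[C@]1(O)[C@@H](C)C(=O)O[C@H]1/C=C(\C)CCCO[Si](C)(C)C(C)(C)C | intermediate
18 | primary alcohol (C2–OH) | C/C(I)=C\[C@@H](OC(C)=O)[C@]1(O)[C@@H](C)C(=O)O[C@H]1/C=C(\C)CCCO | intermediate
19 | aldehyde (C2) | C/C(I)=C\[C@@H](OC(C)=O)[C@]1(O)[C@@H](C)C(=O)O[C@H]1/C=C(\C)CCC=O | intermediate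
20 | macrocyclic allylic alcohol: ten-membered carbocycle C1–C10 fused at C7/C8 to the γ-lactone; 1(10)E, 5E; 2-OH (epimers), 8-OH, 9R-OAc | OC1CC/C(C)=C/[C@@H]2OC(=O)[C@H](C)[C@@]2(O)[C@H](OC(C)=O)/C=C1\C | intermediate
21 | ten-membered (E)-enone lactone (2-oxo-1(10)E,5E; 9R-OAc) | O=C1CC/C(C)=C/[C@@H]2OC(=O)[C@H](C)[C@@]2(O)[C@H](OC(C)=O)/C=C1\C | intermediate
22 | (E)-4-methoxybut-3-en-2-one | CC(=O)/C=C/OC | starting material
23 | lithium dienolate of 22 | [Li+].[O-]C(=C)/C=C/OC | intermediate
24 | (E)-1-methoxypent-1-en-3-one | CCC(=O)/C=C/OC | intermediate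
25 | (1E,3Z)-1-methoxy-3-(tert-butyldimethylsilyloxy)penta-1,3-diene | CO/C=C/C(O[Si](C)(C)C(C)(C)C)=C/C | intermediate
26 | Diels–Alder adduct: briarane skeleton, 1R,10S; 2-oxo; 9R-OAc; 12-OTBS enol ether (C12=C13); 14α-OMe; 11α-Me; 5E | C/C1=C\[C@@H]2OC(=O)[C@H](C)[C@@]2(O)[C@H](OC(C)=O)[C@H]3[C@H](C)C(O[Si](C)(C)C(C)(C)C)=C[C@H](OC)[C@]3(C)C(=O)CC1 | intermediate
27 | (9R)-alcohol adduct | C/C1=C\[C@@H]2OC(=O)[C@H](C)[C@@]2(O)[C@H](O)[C@H]3[C@H](C)C(O[Si](C)(C)C(C)(C)C)=C[C@H](OC)[C@]3(C)C(=O)CC1 | intermediate
28 | 2,9-diketone | C/C1=C\[C@@H]2OC(=O)[C@H](C)[C@@]2(O)C(=O)[C@H]3[C@H](C)C(O[Si](C)(C)C(C)(C)C)=C[C@H](OC)[C@]3(C)C(=O)CC1 | intermediate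
29 | bis-TMS enol ether (C2=C3 TMS enol ether, 8-OTMS) | C/C1=C\[C@@H]2OC(=O)[C@H](C)[C@@]2(O[Si](C)(C)C)C(=O)[C@H]3[C@H](C)C(O[Si](C)(C)C(C)(C)C)=C[C@H](OC)[C@]3(C)C(O[Si](C)(C)C)=CC1 | intermediate
30 | (3Z)-dienone: 2,9-dioxo-3Z,5E; 8-OTMS | C/C1=C\[C@@H]2OC(=O)[C@H](C)[C@@]2(O[Si](C)(C)C)C(=O)[C@H]3[C@H](C)C(O[Si](C)(C)C(C)(C)C)=C[C@H](OC)[C@]3(C)C(=O)/C=C\1 | intermediate
31 | (2S,9S)-diol; 8-OTMS | C/C1=C\[C@@H]2OC(=O)[C@H](C)[C@@]2(O[Si](C)(C)C)[C@@H](O)[C@H]3[C@H](C)C(O[Si](C)(C)C(C)(C)C)=C[C@H](OC)[C@]3(C)[C@@H](O)/C=C\1 | intermediate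
32 | 2,9-diacetate; 8-OTMS | C/C1=C\[C@@H]2OC(=O)[C@H](C)[C@@]2(O[Si](C)(C)C)[C@@H](OC(C)=O)[C@H]3[C@H](C)C(O[Si](C)(C)C(C)(C)C)=C[C@H](OC)[C@]3(C)[C@@H](OC(C)=O)/C=C\1 | intermediate
33 | cyclohexenone (12-oxo-13-ene, 11α-Me, 8-OH free) | C/C1=C\[C@@H]2OC(=O)[C@H](C)[C@@]2(O)[C@@H](OC(C)=O)[C@H]3[C@H](C)C(=O)C=C[C@]3(C)[C@@H](OC(C)=O)/C=C\1 | intermediate
34 | TMS dienol ether (C11=C12(OTMS)–C13=C14; 8-OTMS) | C/C1=C\[C@@H]2OC(=O)[C@H](C)[C@@]2(O[Si](C)(C)C)[C@@H](OC(C)=O)[C@H]3C(C)=C(O[Si](C)(C)C)C=C[C@]3(C)[C@@H](OC(C)=O)/C=C\1 | intermediate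
35 | (11R)-cyclohexenone (11β-Me) | C/C1=C\[C@@H]2OC(=O)[C@H](C)[C@@]2(O)[C@@H](OC(C)=O)[C@H]3[C@@H](C)C(=O)C=C[C@]3(C)[C@@H](OC(C)=O)/C=C\1 | intermediate
36 | C14 boronate (14α-Bpin ketone) | C/C1=C\[C@@H]2OC(=O)[C@H](C)[C@@]2(O)[C@@H](OC(C)=O)[C@H]3[C@@H](C)C(=O)C[C@H](B4OC(C)(C)C(C)(C)O4)[C@]3(C)[C@@H](OC(C)=O)/C=C\1 | intermediate
37 | (14S)-hydroxy ketone | C/C1=C\[C@@H]2OC(=O)[C@H](C)[C@@]2(O)[C@@H](OC(C)=O)[C@H]3[C@@H](C)C(=O)C[C@H](O)[C@]3(C)[C@@H](OC(C)=O)/C=C\1 | intermediate
38 | 14-butanoate (3Z,5E-diene, C16 methyl; all other centres as target) | C/C1=C\[C@@H]2OC(=O)[C@H](C)[C@@]2(O)[C@@H](OC(C)=O)[C@H]3[C@@H](C)C(=O)C[C@H](OC(=O)CCC)[C@]3(C)[C@@H](OC(C)=O)/C=C\1 | intermediate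
39 | 5,6-epoxide (trans; oxygen on the face that leads to the 6R alcohol) | C[C@]14O[C@H]4[C@@H]2OC(=O)[C@H](C)[C@@]2(O)[C@@H](OC(C)=O)[C@H]3[C@@H](C)C(=O)C[C@H](OC(=O)CCC)[C@]3(C)[C@@H](OC(C)=O)/C=C\1 | intermediate
40 | (6R)-allylic alcohol (6-hydroxy-5(16)-ene; 6-epi-deschloro-6-hydroxy target) | C=C1[C@@H](O)[C@@H]2OC(=O)[C@H](C)[C@@]2(O)[C@@H](OC(C)=O)[C@H]3[C@@H](C)C(=O)C[C@H](OC(=O)CCC)[C@]3(C)[C@@H](OC(C)=O)/C=C\1 | intermediate
41 | ptilosarcone (1R,2S,3Z,6S,7R,8R,9S,10S,11R,14S,17R) | C=C1/C=C\[C@H](OC(C)=O)[C@]2(C)[C@H]([C@@H](C)C(=O)C[C@@H]2OC(=O)CCC)[C@H](OC(C)=O)[C@]2(O)[C@@H](C)C(=O)O[C@H]2[C@H]1Cl | target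

**Step count.** 28 steps in total. The longest linear sequence is 25 steps (steps 1, 2, 4–13 and 16–28, from 1 to 41).

**Steps most likely to fail, with fallbacks**

Step 16 (cycloaddition). The twisted, trisubstituted enone may be too unreactive for a concerted cycloaddition, so that the diene is lost by hydrolysis or oligomerisation, and the diene may add to both alkene faces. Fallback: starting again from 21 and 25, the annulation is run as a stepwise ionic double Michael sequence under catalytic triflimide (Tf2NH, CH2Cl2, −78 °C). Mukaiyama–Michael addition of C11 of the diene to C10 with silyl transfer to O2 gives the silyl enol ether–vinylogous ester Michael adduct F1, which is not isolated. Intramolecular Mukaiyama–Michael addition of C1 to C14 then closes the ring and returns the silyl group to O12, so the sequence comes back to the route at 26. The first C–C bond still forms anti to the C9–C8 ring bond, so the facial argument is unchanged, while the stepwise mode tolerates more hindered partners.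

Step 12 (ring closure). Oligomerisation or protodehalogenation of the alkenylchromium may outrun closure of the strained ten-membered E,E-diene ring. Fallback: starting from 15, the silyl ether is cleaved (HF·pyridine) to the alkynyl alcohol F2, which is oxidised (Dess–Martin) to the ynal F3. A nickel-catalysed reductive alkyne–aldehyde macrocyclisation (Ni(cod)2, N-heterocyclic carbene ligand, Et3B, high dilution) then forms C1–C2 with syn delivery of hydrogen to C10. This gives the same E allylic alcohol and comes back to the route at 20 without the vinyl iodide.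

Step 5 (alkynylation). The acetylide may attack or enolise the less hindered γ-lactone, or add twice. Fallback: starting from 9, the dioxolanone is opened with the magnesium amide of N,O-dimethylhydroxylamine (MeNHOMe·HCl, i-PrMgCl, THF, −20 °C), which gives the Weinreb amide F4 with loss of pivalaldehyde. 1-Propynylmagnesium bromide then adds once to the amide and comes back to the route at 11.

Further compounds
F1 | step 16 | Mukaiyama–Michael adduct (C1=C2 TBS enol ether; C10 bears the 4-methoxy-1-methyl-2-oxobut-3-enyl chain) | C/C1=C\[C@@H]2OC(=O)[C@H](C)[C@@]2(O)[C@H](OC(C)=O)[C@@H]([C@H](C)C(=O)/C=C/OC)C(C)=C(O[Si](C)(C)C(C)(C)C)CC1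
F2 | step 12 | alkynyl alcohol (desilylated 15) | CC#C[C@@H](OC(C)=O)[C@]1(O)[C@@H](C)C(=O)O[C@H]1/C=C(\C)CCCO
F3 | step 12 | ynal | CC#C[C@@H](OC(C)=O)[C@]1(O)[C@@H](C)C(=O)O[C@H]1/C=C(\C)CCC=O
F4 | step 5 | Weinreb amide lactone | CON(C)C(=O)[C@]1(O)CC(=O)O[C@H]1/C=C(\C)CCCO[Si](C)(C)C(C)(C)C
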